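(The numbers in the tables are simulated with made-up constants.)

Follow the ratio c(isomer of the product)/c(target), which climbs with time in this flask, and solve it at both ends.

- theta: starting material 5.0 × 10⁻⁴ M; partner 1.25 mM; free catalyst 2.5 µM; the very flask that is asked about, followed so far
- flask: starting material 5.0 × 10⁻⁴ M; partner 1.25 mM; free catalyst 2.5 µM; time 2.5 min

theta run (percent of the starting material charged)

| time / s | isomer of the product / % | target / % |
|---|---|---|
| 10.0 | 16 | 70 |
| 25.0 | 23 | 68 |
| 50.0 | 27 | 61 |
| 80.0 | 39 | 54 |

(each reading ± 2 percentage points)

* ratio of isomer of the product to target at 0.060 s
* ratio of isomer of the product to target at 2.5 min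

- steps that have been proposed: starting material + partner <-> target; starting material + partner <-> isomer of the product; target + free catalyst <-> isomer of the product + free catalyst; free catalyst <-> dormant form; free catalyst -> spent catalyst

Carry one number from the readings: the fraction of target that outlasts the span from 10.0 s to 80.0 s, 0.771, the keep factor. The next span, up to 2.5 min, is just as long.

Now take two extreme flasks. If the loss of target stops after the last reading, the ratio stays at 0.722. If the loss goes on unchanged, apply the keep factor once more: c(target) reaches 41.7%. Hold the sum of the two products at its mean reading, 89.5%, and the ratio comes to 1.15. I place this flask between them, nearer the upper end: target dropped 9 percentage points in the 0.667 min up to the third reading and 7 points in the 0.500 min after it, so the readings show no clear slowing within their scatter of 2 points.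

At the early end, 0.060 s lies far before the first reading. Take the ratio read there, 0.229, as my upper estimate for the early ratio, since the ratio read at the last reading is higher than the one at the first.

The forecast gives 0.17 and 1.1, and warns of “an early catalyst burst, before the catalyst goes dormant”. Its late value lies below my 1.15.

The flask gives 0.0946 and 1.09.

    starting material + partner ⇌ target (K = 7200 L mol⁻¹, k = 290 L mol⁻¹ s⁻¹)
    starting material + partner ⇌ isomer of the product (K = 2.40 × 10⁵ L mol⁻¹, k = 26.0 L mol⁻¹ s⁻¹)
    target + free catalyst ⇌ isomer of the product + free catalyst, rate k3*[free catalyst]*[target] forward; the back reaction follows from the equilibrium constant (k = 60000 L mol⁻¹ s⁻¹)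
    free catalyst ⇌ dormant form (K = 13.0, k = 0.230 s⁻¹)
    free catalyst → spent catalyst (k = 0.400 s⁻¹)

In this flask the keep factor foretold 41.7% of target and 44.3% stands at 2.5 min, while the half-life of target, the kinetic product, for going back to starting material and partner is 0.29 min, short against 2.5 min. For the neighbour flask with 4.2 × 10⁻⁶ M of free catalyst, starting from this flask's first reading of target and scaling the loss to the catalyst charge, as if catalyst did the whole of it, gives 29.3% of target at 2.5 min, but that neighbour flask holds 39.6%.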